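**Retrosynthetic overview**
- The strategy rests on unit A being a benzo-fused cyclohexanone: its benzene ring (C4a, C5–OH, C6, C7–CH3, C8, C8a) is fused to the ring holding the C1 ketone, C2, the aryl-bearing C3 and the C4 carbinol. Cutting C4a–C8a and C7–C8 gives a (Z,E)-2-silyloxydiene (C4a, C5, C6, C7) and an ynone (C8a, C8) joined through C4–C3–C2–C1.
- Both rings of unit A are closed last and together, by an intramolecular Diels–Alder reaction followed by dehydrogenation; C3 and C4 are set beforehand on the open chain.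
- C4–C4a comes from a Felkin-controlled Mukaiyama aldol of an α-aryl aldehyde, C2–C3 from an Evans alkylation of the unit B arylacetyl imide, and the C1 ynone from a Weinreb amide after the dienol ether is in place.
- Unit B is built first: Claisen rearrangement places the C7' side chain on 2-hydroxy-4-methylbenzaldehyde, benzannulation gives a 1-naphthol, oxidative dearomatisation installs the C1' ketal, and conjugate reduction plus asymmetric transfer hydrogenation set C4'.
- Ring order: unit B benzene ring (bought), unit B carbocycle (step 5), then the cyclohexanone and benzene rings of unit A together (step 20); ketal hydrolysis, hydrogenolysis and desilylation finish.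

Key step: step 20

**Remarks.** Unprimed locants are those of unit A of the target, primed locants those of unit B. "Ar" is the protected unit B group (4'R)-8'-(benzyloxy)-4'-[(tert-butyldimethylsilyl)oxy]-6'-methyl-3',4'-dihydro-2'H-spiro[1,3-dioxolane-2,1'-naphthalen]-7'-yl (C1' ketone as ethylene ketal, C8' phenol as benzyl ether, C4' alcohol as TBS ether). Assumption: acid 9 is drawn as the (E) isomer expected from the carboxylate ylide; any (Z) isomer would converge in step 5.

**Step 1**
Reactants: 1 2-hydroxy-4-methylbenzaldehyde; 2 allyl bromide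
Product: 3 2-(allyloxy)-4-methylbenzaldehyde
Conditions: K2CO3, DMF, 60 °C
Reagents that add atoms: none
Why: Williamson etherification of the phenoxide with the allylic bromide (SN2).

**Step 2**
Reactants: 3 2-(allyloxy)-4-methylbenzaldehyde
Product: 5 3-allyl-2-hydroxy-4-methylbenzaldehyde, via ortho-dienone 4 (not isolated)
Conditions: N,N-diethylaniline, 190 °C
Reagents that add atoms: none
Why: Aromatic Claisen rearrangement ([3,3]) should deliver the allyl group to the only free ortho carbon, between OH and CH3, and the dienone tautomerises to the phenol.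

**Step 3**
Reactants: 5 3-allyl-2-hydroxy-4-methylbenzaldehyde
Product: 6 3-allyl-2-(benzyloxy)-4-methylbenzaldehyde
Conditions: BnBr, K2CO3, DMF, 60 °C
Reagents that add atoms: benzyl bromide, BrCc1ccccc1
Why: Williamson etherification protects the future C8' phenol as a benzyl ether that lasts until hydrogenolysis.

**Step 4**
Reactants: 6 3-allyl-2-(benzyloxy)-4-methylbenzaldehyde; 7 (2-carboxyethyl)triphenylphosphonium bromide
Product: 9 (E)-4-[3-allyl-2-(benzyloxy)-4-methylphenyl]but-3-enoic acid, via phosphonium ylide 8 (not isolated)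
Conditions: KOtBu (2.2 equiv), THF, 0 °C → rt; aq. HCl work-up
Reagents that add atoms: none
Why: Wittig olefination with the carboxylate-bearing ylide should give the β,γ-unsaturated acid, which holds the four carbons of the second ring of unit B.

**Step 5**
Reactants: 9 (E)-4-[3-allyl-2-(benzyloxy)-4-methylphenyl]but-3-enoic acid
Product: 11 6-allyl-5-(benzyloxy)-7-methylnaphthalen-1-ol, via naphthyl acetate 10 (not isolated)
Conditions: Ac2O, NaOAc, 140 °C; evaporate; K2CO3 (cat.), MeOH, rt
Reagents that add atoms: none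
Why: Benzannulation of a 4-arylbut-3-enoic acid through its mixed anhydride closes the ring onto the only free ortho carbon, and the resulting acetate is methanolysed in the same flask.

**Step 6**
Reactants: 11 6-allyl-5-(benzyloxy)-7-methylnaphthalen-1-ol
Product: 13 7'-allyl-8'-(benzyloxy)-6'-methyl-4'H-spiro[1,3-dioxolane-2,1'-naphthalen]-4'-one, via hydroxyethoxy naphthol 12 (not isolated)
Conditions: PhI(OAc)2 (2.2 equiv), HOCH2CH2OH (10 equiv), MeCN, 0 °C → rt
Reagents that add atoms: ethylene glycol, OCCO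
Why: Oxidative dearomatisation of the 1-naphthol places the glycol at the para carbon (peri to OBn) and a second oxidation closes the spiro-dioxolane, so C1' is formed already protected and C4' as a free ketone.

**Step 7**
Reactants: 13 quinone monoketal
Product: 14 7'-allyl-8'-(benzyloxy)-6'-methyl-2',3'-dihydro-4'H-spiro[1,3-dioxolane-2,1'-naphthalen]-4'-one
Conditions: [(Ph3P)CuH]6 (0.4 equiv), H2O (5 equiv), toluene, rt
Reagents that add atoms: none
Why: Copper hydride conjugate reduction should saturate only the enone C=C, leaving the allyl group, the benzyl ether and the ketal.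

**Step 8**
Reactants: 14 saturated ketone
Product: 15 (4'R)-7'-allyl-8'-(benzyloxy)-6'-methyl-3',4'-dihydro-2'H-spiro[1,3-dioxolane-2,1'-naphthalen]-4'-ol
Conditions: RuCl[(R,R)-TsDPEN](p-cymene) (1 mol %), HCO2H/Et3N (5:2), CH2Cl2, 30 °C
Reagents that add atoms: none
Why: Noyori asymmetric transfer hydrogenation of this tetralone-type aryl alkyl ketone with the (R,R) catalyst should give the (R) benzylic alcohol, which sets C4', without touching the alkene.

**Step 9**
Reactants: 15 (R)-alcohol
Product: 16 (4'R)-7'-allyl-8'-(benzyloxy)-4'-[(tert-butyldimethylsilyl)oxy]-6'-methyl-3',4'-dihydro-2'H-spiro[1,3-dioxolane-2,1'-naphthalene]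
Conditions: TBSCl, imidazole, DMF, rt
Reagents that add atoms: tert-butyldimethylsilyl chloride, CC(C)(C)[Si](C)(C)Cl
Why: Silylation of the secondary benzylic alcohol gives an ether that tolerates the bases, hydrides and Lewis acid used later.

**Step 10**
Reactants: 16 allyl arene Ar–CH2CH=CH2
Product: 18 2-Ar-acetic acid, via arylacetaldehyde 17 (not isolated)
Conditions: OsO4 (2 mol %), NaIO4, 2,6-lutidine, dioxane/H2O, rt; then NaClO2, NaH2PO4, 2-methyl-2-butene, tBuOH/H2O, 0 °C
Reagents that add atoms: sodium periodate, [Na+].[O-]I(=O)(=O)=O; sodium chlorite, [Na+].[O-]Cl=O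
Why: Lemieux–Johnson cleavage of the terminal alkene followed by Pinnick oxidation of the crude aldehyde should give the arylacetic acid without attack on the arene, ketal or silyl ether.

**Step 11**
Reactants: 18 2-Ar-acetic acid; 19 (R)-4-benzyl-1,3-oxazolidin-2-one
Product: 21 (4R)-4-benzyl-3-(2-Ar-acetyl)-1,3-oxazolidin-2-one, via mixed pivalic anhydride 20 (not isolated)
Conditions: tBuCOCl, Et3N, THF, −20 °C; then 19, LiCl, −20 °C → rt
Reagents that add atoms: none
Why: N-acylation of the oxazolidinone through the mixed anhydride, with attack at the less hindered arylacetyl carbonyl.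

**Step 12**
Reactants: 21 arylacetyl imide; 22 methyl bromoacetate
Product: 24 methyl (3R)-3-Ar-4-[(4R)-4-benzyl-2-oxo-1,3-oxazolidin-3-yl]-4-oxobutanoate, via sodium enolate 23 (not isolated)
Conditions: NaN(SiMe3)2, THF, −78 °C; then 22, −78 → −40 °C
Reagents that add atoms: none
Why: Evans alkylation, in which the chelated (Z) sodium enolate is alkylated on the face away from the benzyl group of the (R) auxiliary, which sets C3 as (R).

**Step 13**
Reactants: 24 alkylated imide
Product: 26 (4R)-4-Ar-oxolan-2-one, via hydroxy ester 25 (not isolated)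
Conditions: NaBH4, THF/H2O (4:1), 0 °C → rt; work-up at pH 5
Reagents that add atoms: none
Why: Borohydride should reduce the activated exocyclic imide carbonyl (reductive removal of the auxiliary, which is recovered) but not the methyl ester, and the γ-hydroxy ester lactonises.

**Step 14**
Reactants: 26 lactone
Product: 27 (3R)-3-Ar-4-hydroxy-N-methoxy-N-methylbutanamide
Conditions: MeNHOMe·HCl (3 equiv), iPrMgCl (6 equiv), THF, −20 → 0 °C
Reagents that add atoms: N,O-dimethylhydroxylamine hydrochloride, CNOC.Cl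
Why: Aminolysis of the lactone by the magnesium amide gives the Weinreb amide at C1 and frees the C4 primary alcohol.

**Step 15**
Reactants: 27 hydroxy Weinreb amide
Product: 28 (3R)-3-Ar-N-methoxy-N-methyl-4-oxobutanamide
Conditions: Dess–Martin periodinane, NaHCO3, CH2Cl2, 0 °C → rt; used at once
Reagents that add atoms: none
Why: Dess–Martin oxidation under buffered, non-enolising conditions should give the α-aryl aldehyde without loss of configuration at C3.

**Step 16**
Reactants: 29 (E)-pent-3-en-2-one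
Product: 31 (E)-2-(trimethylsilyloxy)penta-1,3-diene, via lithium enolate 30 (not isolated)
Conditions: LiN(iPr)2, THF, −78 °C; Me3SiCl, −78 °C → rt
Reagents that add atoms: chlorotrimethylsilane, C[Si](C)(C)Cl
Why: Kinetic deprotonation at the methyl group and O-silylation give the cross-conjugated enol silane.

**Step 17**
Reactants: 28 α-aryl aldehyde; 31 (E)-2-(trimethylsilyloxy)penta-1,3-diene
Product: 32 (3R,4R,7E)-3-Ar-4-hydroxy-N-methoxy-N-methyl-6-oxonon-7-enamide
Conditions: BF3·OEt2 (2.2 equiv), CH2Cl2, −78 °C; aq. NaHCO3 at −78 °C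
Reagents that add atoms: none
Why: Mukaiyama aldol through an open transition state, in which the enol silane attacks the BF3-bound aldehyde anti to the large aryl group (Felkin–Anh), should give the 3,4-anti adduct; C4 is (R) here and becomes (S) by priority change once C4a is sp2.

**Step 18**
Reactants: 32 aldol adduct
Product: 34 (3R,4S,5Z,7E)-3-Ar-4,6-bis[(tert-butyldimethylsilyl)oxy]-N-methoxy-N-methylnona-5,7-dienamide, via silyl ether ketone 33 (not isolated)
Conditions: TBSOTf (2.5 equiv), Et3N (4 equiv), CH2Cl2, −78 → 0 °C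
Reagents that add atoms: tert-butyldimethylsilyl trifluoromethanesulfonate, CC(C)(C)[Si](C)(C)OS(=O)(=O)C(F)(F)F
Why: O-silylation of the alcohol followed by soft enolisation of the enone toward C4a should give the cross-conjugated dienol silyl ether with the preferred (Z) geometry, in which the C4 chain is cis to the silyloxy group.

**Step 19**
Reactants: 34 dienol ether Weinreb amide; 35 ethynylmagnesium bromide
Product: 36 (5R,6S,7Z,9E)-5-Ar-6,8-bis[(tert-butyldimethylsilyl)oxy]undeca-7,9-dien-1-yn-3-one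
Conditions: THF, 0 °C; poured into cold 5% aq. KHSO4/Et2O, rapid separation
Reagents that add atoms: none
Why: Weinreb ketone synthesis, in which the chelated tetrahedral adduct stops at mono-addition and releases the ynone only on the cold acidic quench, which also keeps the liberated amine from adding to the ynone.

**Step 20**
Reactants: 36 silyloxydiene ynone
Product: 38 (3R,4S)-3-Ar-4,5-bis[(tert-butyldimethylsilyl)oxy]-7-methyl-3,4-dihydronaphthalen-1(2H)-one, via cyclohexadiene 37 (not isolated)
Conditions: toluene (0.01 M), BHT (cat.), 110 °C; then DDQ (1.1 equiv), 0 °C; aq. NaHCO3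
Reagents that add atoms: none
Why: On heating, the s-cis (Z,E)-2-silyloxydiene (C4a=C5–C6=C7) should add across the ynone (C8a≡C8) in a concerted, asynchronous [4+2] cycloaddition that forms C7–C8 (to the ynone β-carbon, the more advanced bond) and C4a–C8a, and DDQ then removes the doubly allylic hydride of cyclohexa-1,4-diene 37 and a proton, so that the dienol ether ends as the C5 aryl silyl ether. The closest known reaction type is the type 1 intramolecular Diels–Alder reaction of 2-silyloxydienes with tethered alkynones followed by quinone dehydrogenation. The cyclohexanone ring (C1, C2, C3, C4, C4a, C8a) closes through the four-atom tether as the tether ring of the cycloaddition, and the future benzene ring (C4a, C5, C6, C7, C8, C8a) closes as the six-membered [4+2] ring. No stereocentre is created in 38: C3 and C4 are carried through unchanged and the transient centres C4a and C7 of 37 are erased on aromatisation. The step needs regio- and chemoselectivity only: the tether enforces C4a–C8a bonding against the electronic bias of the silyloxydiene, the (Z) enol silane keeps the tether on the outside of the s-cis diene, and base-free conditions with oxidation straight after cycloaddition keep the C4 silyloxy group from β-elimination.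

**Step 21**
Reactants: 38 protected bis-tetralone
Product: 39 (3R,4S)-3-[(5R)-1-(benzyloxy)-5-[(tert-butyldimethylsilyl)oxy]-3-methyl-8-oxo-5,6,7,8-tetrahydronaphthalen-2-yl]-4,5-bis[(tert-butyldimethylsilyl)oxy]-7-methyl-3,4-dihydronaphthalen-1(2H)-one
Conditions: PPTS (0.2 equiv), acetone/H2O (9:1), 40 °C
Reagents that add atoms: water, O
Why: Acid-catalysed hydrolysis of the aryl ketal, helped by the ortho-alkoxy arene, under conditions mild enough for the three silyl ethers.

**Step 22**
Reactants: 39 benzyl ether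
Product: 40 (3R,4S)-4,5-bis[(tert-butyldimethylsilyl)oxy]-3-[(5R)-5-[(tert-butyldimethylsilyl)oxy]-1-hydroxy-3-methyl-8-oxo-5,6,7,8-tetrahydronaphthalen-2-yl]-7-methyl-3,4-dihydronaphthalen-1(2H)-one
Conditions: H2 (1 atm), Pd/C (10 wt %), EtOAc, rt
Reagents that add atoms: none
Why: Hydrogenolysis of the aryl benzyl ether should be fast enough to spare the aryl ketones and the silyl-protected benzylic C–O bonds.

**Step 23**
Reactants: 40 tris-silyl ether
Product: 41 (3R,4S)-4,5-dihydroxy-3-[(5R)-1,5-dihydroxy-3-methyl-8-oxo-5,6,7,8-tetrahydronaphthalen-2-yl]-7-methyl-3,4-dihydronaphthalen-1(2H)-one (CNP0228272.3)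
Conditions: HF·pyridine, pyridine, THF, 0 °C → rt
Reagents that add atoms: none
Why: Buffered fluoride cleavage of the aryl and the two benzylic silyl ethers should free the target without dehydrating the 4-hydroxytetralones.

**Compound list** (Ar as defined in the remarks)

1 | 2-hydroxy-4-methylbenzaldehyde | Cc1ccc(C=O)c(O)c1 | starting material
2 | allyl bromide | C=CCBr | starting material
3 | 2-(allyloxy)-4-methylbenzaldehyde | Cc1ccc(C=O)c(OCC=C)c1 | intermediate
4 | 5-allyl-4-methyl-6-oxocyclohexa-1,3-diene-1-carbaldehyde (racemic) | O=CC1=CC=C(C)C(CC=C)C1=O | intermediate (not isolated)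
5 | 3-allyl-2-hydroxy-4-methylbenzaldehyde | Cc1ccc(C=O)c(O)c1CC=C | intermediate
6 | 3-allyl-2-(benzyloxy)-4-methylbenzaldehyde | Cc1ccc(C=O)c(OCc2ccccc2)c1CC=C | intermediate
7 | (2-carboxyethyl)triphenylphosphonium bromide | OC(=O)CC[P+](c1ccccc1)(c1ccccc1)c1ccccc1.[Br-] | starting material
8 | potassium 3-(triphenylphosphoranylidene)propanoate | [K+].[O-]C(=O)CC=P(c1ccccc1)(c1ccccc1)c1ccccc1 | intermediate (not isolated)
9 | (E)-4-[3-allyl-2-(benzyloxy)-4-methylphenyl]but-3-enoic acid | OC(=O)C/C=C/c1ccc(C)c(CC=C)c1OCc1ccccc1 | intermediate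
10 | 6-allyl-5-(benzyloxy)-7-methylnaphthalen-1-yl acetate | CC(=O)Oc1cccc2c(OCc3ccccc3)c(CC=C)c(C)cc12 | intermediate (not isolated)
11 | 6-allyl-5-(benzyloxy)-7-methylnaphthalen-1-ol | Oc1cccc2c(OCc3ccccc3)c(CC=C)c(C)cc12 | intermediate
12 | 6-allyl-5-(benzyloxy)-4-(2-hydroxyethoxy)-7-methylnaphthalen-1-ol | OCCOc1ccc(O)c2cc(C)c(CC=C)c(OCc3ccccc3)c12 | intermediate (not isolated)
13 | 7'-allyl-8'-(benzyloxy)-6'-methyl-4'H-spiro[1,3-dioxolane-2,1'-naphthalen]-4'-one | C=CCc1c(C)cc2c(c1OCc1ccccc1)C1(OCCO1)C=CC2=O | intermediate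
14 | 7'-allyl-8'-(benzyloxy)-6'-methyl-2',3'-dihydro-4'H-spiro[1,3-dioxolane-2,1'-naphthalen]-4'-one | C=CCc1c(C)cc2c(c1OCc1ccccc1)C1(OCCO1)CCC2=O | intermediate
15 | (4'R)-7'-allyl-8'-(benzyloxy)-6'-methyl-3',4'-dihydro-2'H-spiro[1,3-dioxolane-2,1'-naphthalen]-4'-ol | C=CCc1c(C)cc2c(c1OCc1ccccc1)C1(OCCO1)CC[C@H]2O | intermediate
16 | (4'R)-7'-allyl-8'-(benzyloxy)-4'-[(tert-butyldimethylsilyl)oxy]-6'-methyl-3',4'-dihydro-2'H-spiro[1,3-dioxolane-2,1'-naphthalene] | C=CCc1c(C)cc2c(c1OCc1ccccc1)C1(OCCO1)CC[C@H]2O[Si](C)(C)C(C)(C)C | intermediate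
17 | 2-Ar-acetaldehyde | O=CCc1c(C)cc2c(c1OCc1ccccc1)C1(OCCO1)CC[C@H]2O[Si](C)(C)C(C)(C)C | intermediate (not isolated)
18 | 2-Ar-acetic acid | OC(=O)Cc1c(C)cc2c(c1OCc1ccccc1)C1(OCCO1)CC[C@H]2O[Si](C)(C)C(C)(C)C | intermediate
19 | (R)-4-benzyl-1,3-oxazolidin-2-one | O=C1N[C@H](Cc2ccccc2)CO1 | starting material
20 | 2-Ar-acetic pivalic anhydride | CC(C)(C)C(=O)OC(=O)Cc1c(C)cc2c(c1OCc1ccccc1)C1(OCCO1)CC[C@H]2O[Si](C)(C)C(C)(C)C | intermediate (not isolated)
21 | (4R)-4-benzyl-3-(2-Ar-acetyl)-1,3-oxazolidin-2-one | O=C(Cc1c(C)cc2c(c1OCc1ccccc1)C1(OCCO1)CC[C@H]2O[Si](C)(C)C(C)(C)C)N1[C@H](Cc2ccccc2)COC1=O | intermediate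
22 | methyl bromoacetate | COC(=O)CBr | starting material
23 | sodium (Z)-enolate of imide 21 | [Na+].[O-]/C(=C\c1c(C)cc2c(c1OCc1ccccc1)C1(OCCO1)CC[C@H]2O[Si](C)(C)C(C)(C)C)N1[C@H](Cc2ccccc2)COC1=O | intermediate (not isolated)
24 | methyl (3R)-3-Ar-4-[(4R)-4-benzyl-2-oxo-1,3-oxazolidin-3-yl]-4-oxobutanoate | COC(=O)C[C@H](c1c(C)cc2c(c1OCc1ccccc1)C1(OCCO1)CC[C@H]2O[Si](C)(C)C(C)(C)C)C(=O)N1[C@H](Cc2ccccc2)COC1=O | intermediate
25 | methyl (3R)-3-Ar-4-hydroxybutanoate | COC(=O)C[C@H](c1c(C)cc2c(c1OCc1ccccc1)C1(OCCO1)CC[C@H]2O[Si](C)(C)C(C)(C)C)CO | intermediate (not isolated)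
26 | (4R)-4-Ar-oxolan-2-one | O=C1C[C@H](c2c(C)cc3c(c2OCc2ccccc2)C2(OCCO2)CC[C@H]3O[Si](C)(C)C(C)(C)C)CO1 | intermediate
27 | (3R)-3-Ar-4-hydroxy-N-methoxy-N-methylbutanamide | CON(C)C(=O)C[C@H](c1c(C)cc2c(c1OCc1ccccc1)C1(OCCO1)CC[C@H]2O[Si](C)(C)C(C)(C)C)CO | intermediate
28 | (3R)-3-Ar-N-methoxy-N-methyl-4-oxobutanamide | CON(C)C(=O)C[C@H](c1c(C)cc2c(c1OCc1ccccc1)C1(OCCO1)CC[C@H]2O[Si](C)(C)C(C)(C)C)C=O | intermediate
29 | (E)-pent-3-en-2-one | C/C=C/C(C)=O | starting material
30 | lithium (E)-penta-1,3-dien-2-olate | [Li+].[O-]C(=C)/C=C/C | intermediate (not isolated)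
31 | (E)-2-(trimethylsilyloxy)penta-1,3-diene | C/C=C/C(=C)O[Si](C)(C)C | intermediate
32 | (3R,4R,7E)-3-Ar-4-hydroxy-N-methoxy-N-methyl-6-oxonon-7-enamide | CON(C)C(=O)C[C@H](c1c(C)cc2c(c1OCc1ccccc1)C1(OCCO1)CC[C@H]2O[Si](C)(C)C(C)(C)C)[C@H](O)CC(=O)/C=C/C | intermediate
33 | (3R,4R,7E)-3-Ar-4-[(tert-butyldimethylsilyl)oxy]-N-methoxy-N-methyl-6-oxonon-7-enamide | CON(C)C(=O)C[C@H](c1c(C)cc2c(c1OCc1ccccc1)C1(OCCO1)CC[C@H]2O[Si](C)(C)C(C)(C)C)[C@H](O[Si](C)(C)C(C)(C)C)CC(=O)/C=C/C | intermediate (not isolated)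
34 | (3R,4S,5Z,7E)-3-Ar-4,6-bis[(tert-butyldimethylsilyl)oxy]-N-methoxy-N-methylnona-5,7-dienamide | C/C=C/C(O[Si](C)(C)C(C)(C)C)=C/[C@@H](O[Si](C)(C)C(C)(C)C)[C@@H](c1c(C)cc2c(c1OCc1ccccc1)C1(OCCO1)CC[C@H]2O[Si](C)(C)C(C)(C)C)CC(=O)N(C)OC | intermediate
35 | ethynylmagnesium bromide | C#C[Mg]Br | starting material
36 | (5R,6S,7Z,9E)-5-Ar-6,8-bis[(tert-butyldimethylsilyl)oxy]undeca-7,9-dien-1-yn-3-one | C/C=C/C(O[Si](C)(C)C(C)(C)C)=C/[C@@H](O[Si](C)(C)C(C)(C)C)[C@@H](c1c(C)cc2c(c1OCc1ccccc1)C1(OCCO1)CC[C@H]2O[Si](C)(C)C(C)(C)C)CC(=O)C#C | intermediate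
37 | (3R,4S)-3-Ar-4,5-bis[(tert-butyldimethylsilyl)oxy]-7-methyl-3,4,4a,7-tetrahydronaphthalen-1(2H)-one (C4a and C7 not assigned) | CC1C=C(O[Si](C)(C)C(C)(C)C)C2C(=C1)C(=O)C[C@H](c1c(C)cc3c(c1OCc1ccccc1)C1(OCCO1)CC[C@H]3O[Si](C)(C)C(C)(C)C)[C@@H]2O[Si](C)(C)C(C)(C)C | intermediate (not isolated)
38 | (3R,4S)-3-Ar-4,5-bis[(tert-butyldimethylsilyl)oxy]-7-methyl-3,4-dihydronaphthalen-1(2H)-one | Cc1cc(O[Si](C)(C)C(C)(C)C)c2c(c1)C(=O)C[C@H](c1c(C)cc3c(c1OCc1ccccc1)C1(OCCO1)CC[C@H]3O[Si](C)(C)C(C)(C)C)[C@@H]2O[Si](C)(C)C(C)(C)C | intermediate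
39 | (3R,4S)-3-[(5R)-1-(benzyloxy)-5-[(tert-butyldimethylsilyl)oxy]-3-methyl-8-oxo-5,6,7,8-tetrahydronaphthalen-2-yl]-4,5-bis[(tert-butyldimethylsilyl)oxy]-7-methyl-3,4-dihydronaphthalen-1(2H)-one | Cc1cc(O[Si](C)(C)C(C)(C)C)c2c(c1)C(=O)C[C@H](c1c(C)cc3c(c1OCc1ccccc1)C(=O)CC[C@H]3O[Si](C)(C)C(C)(C)C)[C@@H]2O[Si](C)(C)C(C)(C)C | intermediate
40 | (3R,4S)-4,5-bis[(tert-butyldimethylsilyl)oxy]-3-[(5R)-5-[(tert-butyldimethylsilyl)oxy]-1-hydroxy-3-methyl-8-oxo-5,6,7,8-tetrahydronaphthalen-2-yl]-7-methyl-3,4-dihydronaphthalen-1(2H)-one | Cc1cc(O[Si](C)(C)C(C)(C)C)c2c(c1)C(=O)C[C@H](c1c(C)cc3c(c1O)C(=O)CC[C@H]3O[Si](C)(C)C(C)(C)C)[C@@H]2O[Si](C)(C)C(C)(C)C | intermediate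
41 | (3R,4S)-4,5-dihydroxy-3-[(5R)-1,5-dihydroxy-3-methyl-8-oxo-5,6,7,8-tetrahydronaphthalen-2-yl]-7-methyl-3,4-dihydronaphthalen-1(2H)-one | Cc1cc(O)c2c(c1)C(=O)C[C@H](c1c(C)cc3c(c1O)C(=O)CC[C@H]3O)[C@@H]2O | target

**Step count and risks**

Total step count: 23. Longest linear sequence: 22 steps (steps 1–15 and 17–23; step 16 is a one-step branch).

Most likely to fail:

1. Step 20 (key step). The cycloaddition is electronically mismatched, because the nucleophilic diene terminus C4a must bond to the ynone α-carbon. It may therefore be slower than thermal loss of silanol across C4–C4a, hydrolysis of the dienol ether or oligomerisation of the terminal ynone, and any (E) enol silane cannot cyclise. Fallback: the same two bonds are made from 36 by metal catalysis instead of by the thermal pericyclic reaction. Ni(cod)2 (zerovalent nickel) with tris(2-biphenylyl) phosphite in THF at room temperature is known to convert dienynes, silyloxydienes included, into cyclohexa-1,4-dienes through a nickelacycle and reductive elimination, a path that is not governed by the frontier-orbital mismatch. This should give 37 without heating, and DDQ as in the main route returns to 38; no new compound is made (F0).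

2. Step 17. BF3 may ionise the electron-rich aryl ketal or promote oxa-Michael closure of the aldol onto its own enone, the α-aryl aldehyde may lose configuration at C3 by enolisation, and the 2,6-disubstituted aryl group may erode the Felkin preference. Fallback: a boron aldol through a closed transition state, without a free Lewis acid. Ketone 29 is converted with (c-C6H11)2BCl and Et3N in Et2O into (E)-penta-1,3-dien-2-yl dicyclohexylborinate F1, which is added to aldehyde 28 at −78 °C. Oxidative work-up (H2O2, pH 7 buffer, MeOH) should give aldol 32, still with Felkin preference though probably at a lower level, so the C4 epimers would be separated on silica; the route is rejoined at 32.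

3. Step 6. The double oxidation may stop at 12, adventitious water may lead to the 1,4-naphthoquinone, or the glycol may add ortho instead of para. Fallback: oxidation and ketal choice are separated. Naphthol 11 is oxidised with PhI(OAc)2 in methanol, the best-established medium for this dearomatisation, to 6-allyl-5-(benzyloxy)-4,4-dimethoxy-7-methylnaphthalen-1(4H)-one F2. Ketal exchange with ethylene glycol (PPTS or catalytic BF3·OEt2, CH2Cl2, molecular sieves) then gives the dioxolane and rejoins the route at 13.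

**Further compounds**

F0 | step 20 | none | none
F1 | step 17 | (E)-penta-1,3-dien-2-yl dicyclohexylborinate | C/C=C/C(=C)OB(C1CCCCC1)C1CCCCC1
F2 | step 6 | 6-allyl-5-(benzyloxy)-4,4-dimethoxy-7-methylnaphthalen-1(4H)-one | C=CCc1c(C)cc2c(c1OCc1ccccc1)C(OC)(OC)C=CC2=O
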